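Time was given: amber, ochre and grey each stood 50 min, and they differed in their free base, so I looked for what free base does to the electrophile per minute.

in all of them: electrophile 0.36 M; protic impurity 0.108 M

| run | free base | protonated nucleophile | scavenger | remark | time |
|---|---|---|---|---|---|
| Tuesday's | 0.55 equiv | 1.2 equiv | 0.30 equiv | run made earlier |  |
| Friday's | 1.6 equiv | 1.2 equiv | 0.30 equiv | run made earlier |  |
| amber | 1.10 equiv | 1.20 equiv | 0.300 equiv |  | 50 min |
| ochre | 1.70 equiv | 1.20 equiv | 0.300 equiv |  | 50 min |
| grey | 2.50 equiv | 1.20 equiv | 0.300 equiv |  | 50 min |

- part of the electrophile that has reacted at the end, amber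
- part of the electrophile that has reacted at the end, ochre
- part of the electrophile that has reacted at the end, grey
- what raising the equivalents of free base from its lowest to its highest value here does to the part of the electrophile that has reacted (changes below 5 percentage points count as none) (no change / it rises / it falls)

- percentages count the electrophile that a species holds: one idle adduct B counts as two
- product is meant together with its idle adduct B
- acid set free is meant together with its idle adduct A
- what was read earlier has a scatter of 1 percentage point, one standard deviation
- what may be going on: acid set free + scavenger -> scavenged by-product; electrophile + nucleophile -> acid set free + product; nucleophile + acid set free <-> idle adduct A; nucleophile + acid set free <-> protonated nucleophile; acid set free + free base <-> salt of the base; electrophile + protic impurity -> quenched substrate; electrophile + product <-> idle adduct B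
- in an amount of product, one idle adduct B counts as one product
- what has gone from electrophile into another species counts as reacted, even if it can come back

| run | time / min | electrophile / % | product / % |
|---|---|---|---|
| Tuesday's | 3.00 | 68.1 | 3.0 |
| Tuesday's | 5.00 | 63.7 | 3.7 |
| Tuesday's | 10.0 | 57.3 | 6.8 |
| Tuesday's | 20.0 | 51.2 | 9.7 |
| Tuesday's | 40.0 | 41.2 | 15.9 |
| Friday's | 3.00 | 66.1 | 3.8 |
| Friday's | 8.00 | 54.5 | 8.2 |
| Friday's | 15.0 | 46.6 | 15.1 |
| Friday's | 25.0 | 35.6 | 15.5 |
| Friday's | 40.0 | 29.9 | 23.2 |

(standard deviation of a reading: 1 percentage point)

I read the two runs against each other, first row by first row and last row by last row. In the first row, at 3.00 min, Tuesday's flask held 68.1 % of its electrophile and Friday's 66.1 %, a gap of 2 percentage points between flasks with 0.55 equiv and 1.6 equiv of free base. Both losses stood near the share that the protic impurity can take one for one, 30.0 % of the charge, and I made that share the zero of my scale. In the last row, at 40.0 min, the gap had grown to 11 points, so I looked for the free base in the part above that zero.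

Treating the electrophile beyond that share as a pseudo-first-order decay, I read a constant of 0.0133 min⁻¹ for Tuesday's flask and 0.0213 min⁻¹ for Friday's. I call the base order the power of the free base charge to which this constant answers. Read from these two flasks, with their scatter in it, the base order was 0.443. The symmetric case gives the zero for it: in the proton exchange between protonated nucleophile and free base taken by itself, nucleophile and salt of the base arise one for one, and while both partners stay near their charges mass action gives order 0.5 in each partner.

Scaling Tuesday's constant by this power, I reckoned at 50 min 71.6 % reacted for amber, 76.5 % for ochre and 80.8 % for grey, a rise of 9.2 points, larger than the margin of 5 points.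

The forecast gave 72 % (67 % to 76 %), 75 % (71 % to 79 %) and 76 % (72 % to 81 %), and for the trend no change, with the ground: “Amber already frees most of the nucleophile”. On the trend it and I parted.

The flasks gave 70.5 %, 75.5 % and 79.4 %, and on the trend the answer was: it rises, by 8.9 points. Nucleophile at 50.0 min stood at 0.0655 M in amber and 0.103 M in grey, a ratio of 1.57, where the base order gives 1.44 for the ratio of the two constants.

    acid set free + scavenger → scavenged by-product (k = 0.0670 L mol⁻¹ s⁻¹)
    electrophile + nucleophile → acid set free + product (k = 0.00190 L mol⁻¹ s⁻¹)
    nucleophile + acid set free ⇌ idle adduct A, settled at all times (K = 1.10 L mol⁻¹)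
    nucleophile + acid set free ⇌ protonated nucleophile, settled at all times (K = 1800 L mol⁻¹)
    acid set free + free base ⇌ salt of the base, settled at all times (K = 400 L mol⁻¹)
    electrophile + protic impurity → quenched substrate (k = 0.0540 L mol⁻¹ s⁻¹)
    electrophile + product ⇌ idle adduct B, settled at all times (K = 29.0 L mol⁻¹)

A neighbour of ochre was charged with 0.480 equiv of protonated nucleophile in place of 1.20 equiv; with the base order taken over for that partner, since the symmetric case gives both partners one order, I reckoned 66.2 % reacted at 50 min. The computed neighbour had 62.3 % reacted.

The earlier runs and the new flask were computed on assumed constants.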